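**Plan**
- Retrosynthesis: remove the silyl and benzyl groups and the ring A 2-O-methyl group, then cut ring A at C1–C2 and C5–C6 (Diels–Alder), then the butynoate C–O bond to ring B and the propanoate–acetyl C–C bond of the diene.
- Enabling feature: ring A C1 (with the depside carbonyl) and C6 (with its methyl) are a but-2-ynoate already esterified to the ring B 4-oxygen; C2–C5, the oxygens on C2 and C4 and the CH2O carbon on C3 are a 1,3-dioxygenated silyl ketene acetal diene.
- Forward: the diene is made from methyl 3-hydroxypropanoate and acetyl chloride; ring B is bought as 2,4-dihydroxy-3,6-dimethylbenzoic acid, protected as benzyl ester and 2-benzyl ether, and acylated at O4 with but-2-ynoic acid.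
- Ring A is the only ring made; it closes by cycloaddition and aromatisation on the intact depside ester, followed by O-methylation, hydrogenolysis and desilylation.
- Stereochemistry: the target has no stereocentre and no stereogenic double bond, so nothing has to be controlled.

Key step: step 10

Remark: 2,4-dihydroxy-3,6-dimethylbenzoic acid is taken to be a catalogue compound, and the hydroxymethyl group is carried as its tert-butyldiphenylsilyl (TBDPS) ether so that it outlasts the acidic enol ether formation and the hydrogenolysis.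

Step 1
Reactants: 1 methyl 3-hydroxypropanoate
Product: 2 methyl 3-[(tert-butyldiphenylsilyl)oxy]propanoate
Conditions: TBDPSCl (1.1 equiv), imidazole (2.2 equiv), DMF, 0 °C to rt
Reagents that add atoms: tert-butyl(chloro)diphenylsilane (TBDPSCl), CC(C)(C)[Si](Cl)(c1ccccc1)c1ccccc1
Why: Imidazole-promoted silylation of a primary alcohol is routine and should give the robust silyl ether cleanly.

Step 2
Reactants: 2 methyl 3-[(tert-butyldiphenylsilyl)oxy]propanoate; 3 acetyl chloride
Product: 5 methyl 2-{[(tert-butyldiphenylsilyl)oxy]methyl}-3-oxobutanoate (racemic), via lithium ester enolate 4 (not isolated)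
Conditions: LiN(CHMe2)2 (2.05 equiv), 2 (2.0 equiv), THF, −78 °C; then AcCl (1.0 equiv), −78 °C; aq. NH4Cl
Reagents that add atoms: none
Why: Crossed Claisen condensation in which enolate 4 is C-acylated by the acid chloride at −78 °C, a second enolate equivalent deprotonates the β-keto ester as it forms (that equivalent of 2 is recovered), and the low temperature holds back β-elimination of silanolate.

Step 3
Reactants: 5 methyl 2-{[(tert-butyldiphenylsilyl)oxy]methyl}-3-oxobutanoate
Product: 6 methyl (2E)-2-{[(tert-butyldiphenylsilyl)oxy]methyl}-3-methoxybut-2-enoate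
Conditions: HC(OMe)3 (3 equiv), MeOH, TsOH·H2O (3 mol%), rt to 45 °C; Et3N quench
Reagents that add atoms: trimethyl orthoformate, COC(OC)OC; methanol (solvent, exchanges with the orthoester), CO
Why: Acid-catalysed ketalisation by the orthoester followed by loss of methanol is the standard enol etherification of 2-substituted acetoacetates, the TBDPS ether should tolerate catalytic sulfonic acid in an anhydrous medium, and the double-bond geometry is immaterial because both isomers lead to the same dienolate.

Step 4
Reactants: 6 methyl (2E)-2-{[(tert-butyldiphenylsilyl)oxy]methyl}-3-methoxybut-2-enoate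
Product: 8 (1Z)-2-{[(tert-butyldiphenylsilyl)oxy]methyl}-1,3-dimethoxy-1-(trimethylsilyloxy)buta-1,3-diene, via lithium dienolate 7 (not isolated)
Conditions: LiN(CHMe2)2 (1.15 equiv), THF, −78 °C; Me3SiCl (1.3 equiv), −78 to 0 °C; pentane, filtration under argon, used crude
Reagents that add atoms: chlorotrimethylsilane, C[Si](C)(C)Cl
Why: Kinetic γ-deprotonation of the β-methoxy enoate gives the cross-conjugated dienolate 7, which Me3SiCl silylates on oxygen, the established preparation of Brassard-type silyl ketene acetal dienes, and the short enolate lifetime at −78 °C limits loss of silanolate.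

Step 5
Reactants: 9 2,4-dihydroxy-3,6-dimethylbenzoic acid
Product: 10 benzyl 2,4-dihydroxy-3,6-dimethylbenzoate
Conditions: BnBr (1.05 equiv), KHCO3 (1.2 equiv), DMF, rt
Reagents that add atoms: benzyl bromide, BrCc1ccccc1
Why: SN2 alkylation of the carboxylate with a hydrogencarbonate base that is too weak to deprotonate the phenols should give the benzyl ester selectively.

Step 6
Reactants: 10 benzyl 2,4-dihydroxy-3,6-dimethylbenzoate
Product: 11 benzyl 2-hydroxy-4-(methoxymethoxy)-3,6-dimethylbenzoate
Conditions: MOMCl (1.1 equiv), N,N-diisopropylethylamine (1.5 equiv), CH2Cl2, 0 °C to rt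
Reagents that add atoms: chloromethyl methyl ether (MOMCl), COCCl
Why: Williamson-type alkylation with an amine base selects the free 4-hydroxyl, because the 2-hydroxyl is held in a hydrogen bond to the ester carbonyl and flanked by the 3-methyl group.

Step 7
Reactants: 11 benzyl 2-hydroxy-4-(methoxymethoxy)-3,6-dimethylbenzoate
Product: 12 benzyl 2-(benzyloxy)-4-(methoxymethoxy)-3,6-dimethylbenzoate
Conditions: BnBr (1.5 equiv), K2CO3 (2.5 equiv), DMF, 60 °C
Reagents that add atoms: benzyl bromide, BrCc1ccccc1
Why: Williamson etherification with carbonate in a dipolar solvent at raised temperature forces the hydrogen-bonded, hindered 2-hydroxyl to react while the acetal and the benzyl ester are inert.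

Step 8
Reactants: 12 benzyl 2-(benzyloxy)-4-(methoxymethoxy)-3,6-dimethylbenzoate
Product: 13 benzyl 2-(benzyloxy)-4-hydroxy-3,6-dimethylbenzoate
Conditions: conc. HCl (cat.), MeOH–THF, 45 °C
Reagents that add atoms: none
Why: Acid-catalysed acetal exchange with methanol removes the aryl methoxymethyl ether, and the benzyl ether and the di-ortho-substituted benzyl ester are stable to dilute acid.

Step 9
Reactants: 13 benzyl 2-(benzyloxy)-4-hydroxy-3,6-dimethylbenzoate; 14 but-2-ynoic acid
Product: 15 benzyl 2-(benzyloxy)-4-(but-2-ynoyloxy)-3,6-dimethylbenzoate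
Conditions: DCC (1.2 equiv), DMAP (5 mol%), CH2Cl2, −20 to 0 °C
Reagents that add atoms: none
Why: Steglich esterification of the only free phenol, run cold and with only catalytic DMAP to limit conjugate addition of the pyridine to the ynoate.

Step 10
Reactants: 8 (1Z)-2-{[(tert-butyldiphenylsilyl)oxy]methyl}-1,3-dimethoxy-1-(trimethylsilyloxy)buta-1,3-diene; 15 benzyl 2-(benzyloxy)-4-(but-2-ynoyloxy)-3,6-dimethylbenzoate
Product: 17 benzyl 2-(benzyloxy)-4-{[3-({[tert-butyl(diphenyl)silyl]oxy}methyl)-2-hydroxy-4-methoxy-6-methylbenzoyl]oxy}-3,6-dimethylbenzoate, via cyclohexa-1,4-diene cycloadduct 16 (not isolated)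
Conditions: 8 (3 equiv, two portions), toluene (about 2 M in 15), 105 °C, sealed tube, argon; then 0.5 M HCl, THF, 0 °C to rt
Reagents that add atoms: none
Why: Normal-demand Diels–Alder reaction in which the electron-rich silyl ketene acetal diene 8 adds to the electron-poor aryl ynoate 15 in a concerted but strongly asynchronous (4+2) cycloaddition, the diene CH2 terminus bonding to the methyl-bearing β-carbon (ring A C5–C6) and the ketene acetal carbon to the α-carbon (ring A C1–C2) to give cyclohexa-1,4-diene 16. The closest known reaction type is the cycloaddition and aromatisation of Brassard- and Danishefsky-type 1,3-dioxygenated dienes with acetylenic esters to give salicylates; a β-methyl ynoate is a slow dienophile, so excess diene, high concentration and heat are used, helped by the aryl ester being more electron-withdrawing than an alkyl ester. Ring A closes as a six-membered carbocycle by this two-bond intermolecular annulation, after which dilute acid hydrolyses the mixed methyl silyl ketal of 16 and the dienone tautomerises (net loss of methanol and the Me3Si group) to the hydrogen-bonded phenol 17. No stereocentre is created in the product, since the racemic ketal carbon of 16 and the diene geometry are both erased on aromatisation. The step needs regioselectivity, secured by the match of the largest HOMO coefficient at the diene CH2 terminus with the largest LUMO coefficient at the ynoate β-carbon, and chemoselectivity for the ynoate over the hindered ester carbonyls, which silyl ketene acetals do not attack without a Lewis acid; the absence of any free hydroxyl in 15 also protects the diene from protonolysis.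

Step 11
Reactants: 17 benzyl 2-(benzyloxy)-4-{[3-({[tert-butyl(diphenyl)silyl]oxy}methyl)-2-hydroxy-4-methoxy-6-methylbenzoyl]oxy}-3,6-dimethylbenzoate
Product: 18 benzyl 2-(benzyloxy)-4-{[3-({[tert-butyl(diphenyl)silyl]oxy}methyl)-2,4-dimethoxy-6-methylbenzoyl]oxy}-3,6-dimethylbenzoate
Conditions: MeI (3 equiv), K2CO3 (2 equiv), acetone, 40 °C
Reagents that add atoms: iodomethane, CI
Why: Williamson O-methylation of the single free phenol under mild carbonate conditions that the di-ortho-substituted depside ester and the benzyl groups should tolerate, ring B having no free hydroxyl left to compete.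

Step 12
Reactants: 18 benzyl 2-(benzyloxy)-4-{[3-({[tert-butyl(diphenyl)silyl]oxy}methyl)-2,4-dimethoxy-6-methylbenzoyl]oxy}-3,6-dimethylbenzoate
Product: 19 4-{[3-({[tert-butyl(diphenyl)silyl]oxy}methyl)-2,4-dimethoxy-6-methylbenzoyl]oxy}-2-hydroxy-3,6-dimethylbenzoic acid
Conditions: H2 (1 atm), 10% Pd/C, EtOAc, rt
Reagents that add atoms: none
Why: Catalytic hydrogenolysis cleaves the benzyl ester and the aryl benzyl ether together, while the aryl ester persists and the silyl ether, in a non-protic solvent, shields the electron-rich benzylic C–O bond of ring A from reduction.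

Step 13
Reactants: 19 4-{[3-({[tert-butyl(diphenyl)silyl]oxy}methyl)-2,4-dimethoxy-6-methylbenzoyl]oxy}-2-hydroxy-3,6-dimethylbenzoic acid
Product: 20 2-hydroxy-4-{[3-(hydroxymethyl)-2,4-dimethoxy-6-methylbenzoyl]oxy}-3,6-dimethylbenzoic acid (CNP0372912.0)
Conditions: Bu4NF (3 equiv), AcOH (3 equiv), THF, 0 °C to rt; aqueous work-up at pH 4
Reagents that add atoms: none
Why: Fluoride-mediated desilylation buffered with acetic acid should remove the TBDPS group without base-induced cleavage of the depside ester or acid-induced ionisation of the 2,6-dimethoxybenzylic alcohol.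

**Compound list**
1 | methyl 3-hydroxypropanoate | COC(=O)CCO | starting material
2 | methyl 3-[(tert-butyldiphenylsilyl)oxy]propanoate | COC(=O)CCO[Si](c1ccccc1)(c1ccccc1)C(C)(C)C | intermediate
3 | acetyl chloride | CC(=O)Cl | starting material
4 | lithium enolate of 2 (geometry not assigned) | COC(O[Li])=CCO[Si](c1ccccc1)(c1ccccc1)C(C)(C)C | intermediate (not isolated)
5 | methyl 2-{[(tert-butyldiphenylsilyl)oxy]methyl}-3-oxobutanoate (racemic) | COC(=O)C(CO[Si](c1ccccc1)(c1ccccc1)C(C)(C)C)C(C)=O | intermediate
6 | methyl (2E)-2-{[(tert-butyldiphenylsilyl)oxy]methyl}-3-methoxybut-2-enoate (E isomer drawn as the expected main form; the Z isomer serves equally) | COC(=O)/C(CO[Si](c1ccccc1)(c1ccccc1)C(C)(C)C)=C(\C)OC | intermediate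
7 | lithium dienolate of 6 | C=C(OC)/C(CO[Si](c1ccccc1)(c1ccccc1)C(C)(C)C)=C(/OC)O[Li] | intermediate (not isolated)
8 | (1Z)-2-{[(tert-butyldiphenylsilyl)oxy]methyl}-1,3-dimethoxy-1-(trimethylsilyloxy)buta-1,3-diene (1Z drawn, expected from deprotonation through the s-cis ester; geometry without consequence) | C=C(OC)/C(CO[Si](c1ccccc1)(c1ccccc1)C(C)(C)C)=C(/OC)O[Si](C)(C)C | intermediate
9 | 2,4-dihydroxy-3,6-dimethylbenzoic acid | Cc1cc(O)c(C)c(O)c1C(=O)O | starting material
10 | benzyl 2,4-dihydroxy-3,6-dimethylbenzoate | Cc1cc(O)c(C)c(O)c1C(=O)OCc1ccccc1 | intermediate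
11 | benzyl 2-hydroxy-4-(methoxymethoxy)-3,6-dimethylbenzoate | COCOc1cc(C)c(C(=O)OCc2ccccc2)c(O)c1C | intermediate
12 | benzyl 2-(benzyloxy)-4-(methoxymethoxy)-3,6-dimethylbenzoate | COCOc1cc(C)c(C(=O)OCc2ccccc2)c(OCc2ccccc2)c1C | intermediate
13 | benzyl 2-(benzyloxy)-4-hydroxy-3,6-dimethylbenzoate | Oc1cc(C)c(C(=O)OCc2ccccc2)c(OCc2ccccc2)c1C | intermediate
14 | but-2-ynoic acid | CC#CC(=O)O | starting material
15 | benzyl 2-(benzyloxy)-4-(but-2-ynoyloxy)-3,6-dimethylbenzoate | CC#CC(=O)Oc1cc(C)c(C(=O)OCc2ccccc2)c(OCc2ccccc2)c1C | intermediate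
16 | cyclohexa-1,4-diene cycloadduct of 8 and 15 (racemic at the ketal carbon) | COC1=C(CO[Si](c2ccccc2)(c2ccccc2)C(C)(C)C)C(OC)(O[Si](C)(C)C)C(C(=O)Oc2cc(C)c(C(=O)OCc3ccccc3)c(OCc3ccccc3)c2C)=C(C)C1 | intermediate (not isolated)
17 | benzyl 2-(benzyloxy)-4-{[3-({[tert-butyl(diphenyl)silyl]oxy}methyl)-2-hydroxy-4-methoxy-6-methylbenzoyl]oxy}-3,6-dimethylbenzoate | COc1cc(C)c(C(=O)Oc2cc(C)c(C(=O)OCc3ccccc3)c(OCc3ccccc3)c2C)c(O)c1CO[Si](c1ccccc1)(c1ccccc1)C(C)(C)C | intermediate
18 | benzyl 2-(benzyloxy)-4-{[3-({[tert-butyl(diphenyl)silyl]oxy}methyl)-2,4-dimethoxy-6-methylbenzoyl]oxy}-3,6-dimethylbenzoate | COc1cc(C)c(C(=O)Oc2cc(C)c(C(=O)OCc3ccccc3)c(OCc3ccccc3)c2C)c(OC)c1CO[Si](c1ccccc1)(c1ccccc1)C(C)(C)C | intermediate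
19 | 4-{[3-({[tert-butyl(diphenyl)silyl]oxy}methyl)-2,4-dimethoxy-6-methylbenzoyl]oxy}-2-hydroxy-3,6-dimethylbenzoic acid | COc1cc(C)c(C(=O)Oc2cc(C)c(C(=O)O)c(O)c2C)c(OC)c1CO[Si](c1ccccc1)(c1ccccc1)C(C)(C)C | intermediate
20 | 2-hydroxy-4-{[3-(hydroxymethyl)-2,4-dimethoxy-6-methylbenzoyl]oxy}-3,6-dimethylbenzoic acid (CNP0372912.0) | COc1cc(C)c(C(=O)Oc2cc(C)c(C(=O)O)c(O)c2C)c(OC)c1CO | target

**Step count and risks**
Total step count: 13 steps.
Longest linear sequence: 9 steps (9 to 20 through steps 5 to 13); the diene branch from 1 is 8 steps.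

Steps most likely to fail:

Step 10. The cycloaddition to the β-methyl ynoate may be slower than the thermal decay of the diene (desilylation, silyl migration, oligomerisation), leaving 15 unchanged. The fallback sets out from 13 and comes back at 17. Phenol 13 is esterified with buta-2,3-dienoic acid (2-chloro-1-methylpyridinium iodide, Et3N, CH2Cl2, 0 °C) to give benzyl 2-(benzyloxy)-4-(buta-2,3-dienoyloxy)-3,6-dimethylbenzoate F1. Allenoates are much better dienophiles than the isomeric ynoates and are established surrogates for them with ketene acetal dienes. F1 should take up diene 8 across its conjugated C2=C3 bond near room temperature, with the same orientation, to give the exo-methylene cycloadduct F2. The same dilute acid treatment then removes methanol and the Me3Si group and lets the exocyclic double bond move into the ring, giving 17; the same two ring A bonds are formed.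

Step 2. The β-silyloxy ester enolate 4 may lose silanolate by β-elimination, or acetyl chloride may be diverted into O-acylation and ketene formation. The fallback sets out from 1 and comes back at 5. Methyl 3-hydroxypropanoate 1 is deprotonated twice (LiN(CHMe2)2, 2.2 equiv, THF, −78 to −40 °C) to the dilithium alkoxide enolate F3, whose oxide cannot act as a leaving group. Addition to acetaldehyde at −78 °C gives methyl 3-hydroxy-2-(hydroxymethyl)butanoate F4 as a diastereomer mixture. Selective silylation of the primary hydroxyl (TBDPSCl, imidazole, CH2Cl2, 0 °C) gives methyl 2-{[(tert-butyldiphenylsilyl)oxy]methyl}-3-hydroxybutanoate F5, and Dess–Martin oxidation of the secondary alcohol (NaHCO3, CH2Cl2) returns 5.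

Step 13. Cleavage of the hindered silyl ether by buffered fluoride may be slow, and forcing it in the presence of the free salicylic acid invites acyl cleavage at the depside or ionisation of the electron-rich benzylic C–O bond with self-condensation. The fallback sets out from 18 and comes back at 20 by inverting the last two operations. Compound 18, which has no acidic group, is desilylated with unbuffered Bu4NF (THF, 0 °C) to benzyl 2-(benzyloxy)-4-{[3-(hydroxymethyl)-2,4-dimethoxy-6-methylbenzoyl]oxy}-3,6-dimethylbenzoate F6. The two benzyl groups are then removed by hydrogenolysis (H2, 10% Pd/C, EtOAc, stopped after uptake of two equivalents so that the benzylic alcohol is not reduced) to give 20.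

**Further compounds**
F1 | step 10 | benzyl 2-(benzyloxy)-4-(buta-2,3-dienoyloxy)-3,6-dimethylbenzoate | C=C=CC(=O)Oc1cc(C)c(C(=O)OCc2ccccc2)c(OCc2ccccc2)c1C
F2 | step 10 | exo-methylene cycloadduct of 8 and F1 (racemic diastereomer mixture) | COC1=C(CO[Si](c2ccccc2)(c2ccccc2)C(C)(C)C)C(OC)(O[Si](C)(C)C)C(C(=O)Oc2cc(C)c(C(=O)OCc3ccccc3)c(OCc3ccccc3)c2C)C(=C)C1
F3 | step 2 | dilithium alkoxide enolate of methyl 3-hydroxypropanoate | COC(O[Li])=CCO[Li]
F4 | step 2 | methyl 3-hydroxy-2-(hydroxymethyl)butanoate (racemic diastereomer mixture) | COC(=O)C(CO)C(C)O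
F5 | step 2 | methyl 2-{[(tert-butyldiphenylsilyl)oxy]methyl}-3-hydroxybutanoate (racemic diastereomer mixture) | COC(=O)C(CO[Si](c1ccccc1)(c1ccccc1)C(C)(C)C)C(C)O
F6 | step 13 | benzyl 2-(benzyloxy)-4-{[3-(hydroxymethyl)-2,4-dimethoxy-6-methylbenzoyl]oxy}-3,6-dimethylbenzoate | COc1cc(C)c(C(=O)Oc2cc(C)c(C(=O)OCc3ccccc3)c(OCc3ccccc3)c2C)c(OC)c1CO
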